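(The readings stem from a simulated flask for an exercise, noise included.)

**Small charge.** A small charge shows the flask plainly: the readings of epsilon, with 0.070 M of starting material, give product at 0.00420 M/h up to 6.00 h, and those of alpha, with 0.094 M, give 0.00439 M/h up to 6.00 h, so the enzyme's rate stands nearly flat against the charge (zero order).

| setting | alpha | epsilon | red | ochre | amber | teal | grey |
|---|---|---|---|---|---|---|---|
| starting material | 0.094 M | 0.070 M | 0.14 M | 0.14 M | 0.14 M | 0.14 M | 0.14 M |
| second substrate | 0.084 M | 0.084 M | 0.0840 M | 0.120 M | 0.0840 M | 0.0840 M | 0.0600 M |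
| free enzyme | 14 µM | 14 µM | 60 µM | 60 µM | 4.0 µM | 14 µM | 10 µM |
| temperature | 37 °C | 37 °C | 37 °C | 37 °C | 37 °C | 37 °C | 57 °C |
| remark | run made earlier | run made earlier |  |  |  |  |  |
| time |  |  | 30 h | 30 h | 30 h | 30 h | 30 h |

| run | time / h | product / % | starting material / % |
|---|---|---|---|
| alpha | 3.00 | 14 | 56 |
| alpha | 6.00 | 28 | 33 |
| alpha | 10.0 | 42 | 13 |
| alpha | 12.0 | 47 | 9 |
| alpha | 15.0 | 49 | 4 |
| alpha | 20.0 | 55 | 4 |
| epsilon | 1.33 | 8 | 78 |
| epsilon | 4.00 | 25 | 47 |
| epsilon | 6.00 | 36 | 34 |
| epsilon | 10.0 | 56 | 13 |
| epsilon | 15.0 | 64 | 2 |
| epsilon | 20.0 | 62 | 0 |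

(readings scatter by 1.5 percentage points)

- a reading or a percentage of product counts all its forms, free or not
- the earlier runs do not show what temperature does; that part of a forecast is a guess
- no earlier run changes the charge of free enzyme; that part of a forecast is a guess

* the flasks by amount of product, in percent of the starting material charged, highest first, at 30 h (red / ochre / amber / teal / grey)
* the same order at 3.0 h (red / ochre / amber / teal / grey)
* the amount of product, in percent of the starting material charged of the flask you put first, at 30 h
* the amount of product, in percent of the starting material charged of the flask you put last, at 30 h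

**Two rates.** Per enzyme the alpha rate is 313 /h; that it scales with enzyme is my guess. Meanwhile 30.0 % of alpha's charge at 3.00 h is neither starting material nor product. Divided by the squared mean [starting material], this side loss gives 1.75 /M/h in alpha and 1.85 /M/h in epsilon, so I take it to go with [starting material] squared.

**Balance concentration.** Side loss equals the enzyme's rate at a [starting material] of 0.0501 M, which I call the balance concentration; this value holds for 14 µM of enzyme, and on my guess of a rate that scales with enzyme it grows with the root of the enzyme.

**Two extremes.** Far below balance, with second substrate to spare, the enzyme wins, and product tends to the charge itself. Far above it, side loss takes the excess, and product tends to a ceiling free of the charge, of the order of the balance concentration; as a rough choice of mine I take 0.0709 M for it at that enzyme level. I join the two by adding the inverse squares of charge and ceiling, which gives a rough estimate that I call the reach. On alpha the reach is 60.2 % against the 55 % read, so it runs a little high. Assuming one second substrate per product, the second substrate's charge caps it.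

**My reckoning.** My reach for ochre is 72.3 %, under its cap of 85.7 %. Red has the same reach, so I expect it at its cap of 60.0 %. My reach for teal is 45.1 % and for amber 26.1 %. Grey's temperature is unread, so I give it no figure.

**The forecast.** It says ochre > red > teal > grey > amber at 30 h and ochre > red > grey > teal > amber at 3.0 h, with 52 % (42 % to 66 %) first and 26 % (17 % to 34 %) last. Of the stall it says “I read this as an equilibrium”, and its figure for ochre stands below my reach.

**The flasks.** They give ochre > red > teal > amber > grey at 30 h and ochre > red > grey > teal > amber at 3.0 h, with 70.5 % first and 16.6 % last.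

    2 starting material → homo dimer (k = 2.60 × 10⁻⁴ /M/s, Ea = 83.0 kJ/mol)
    second substrate + starting complex ⇌ ternary complex (K = 13.0 /M, k = 7.60 /M/s, Ea = 41.0 kJ/mol, ΔH = −10.0 kJ/mol)
    free enzyme → unfolded enzyme (k = 5.80 × 10⁻⁷ /s, Ea = 282 kJ/mol)
    crystals ⇌ product, rate k4*(cs4 - [product]) while solid is left; crystals form when [product] > cs4 (solubility = 2.50 mM, k = 1.70 × 10⁻⁴ /s)
    ternary complex → free enzyme + product (k = 0.250 /s, Ea = 89.0 kJ/mol)
    starting material + free enzyme ⇌ starting complex (K = 120 /M, k = 48.0 /M/s, Ea = 49.0 kJ/mol, ΔH = −15.0 kJ/mol)
    (constants at 37 °C)

**At rest?** Ochre stands at 70.5 %, against my reach of 72.3 % and above the forecast's range, with 0 % starting material at 30.0 h, and it still shows 70.5 % at 300 h: ochre's product has stopped. Amber's has not: with 3.81 % starting material at 30.0 h, its 21.3 % of product becomes 24.9 % at 300 h, against its reach of 26.1 %. Grey, with 100 % unfolded enzyme at 30.0 h, holds 16.6 % at 300 h.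

**A neighbour.** Ochre's neighbour with 0.072 M of second substrate keeps ochre's enzyme charge, hence a balance concentration of 0.104 M and the reach of 72.3 %, but its cap is 51.4 %, so I expect the cap. It gives 51.4 %, with 0.017 % of its second substrate left, the limiting reagent.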